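The earlier runs and the new flask come from a simulation for an exercise; the scatter is artificial.

I cannot watch the use of G by itself in these runs, where G is made from Z at the same time, but I can watch E, which on the suspects' list forms from G + Q.

the same everywhere: D 7.9 mM (held)

| flask | Z | temperature | remark | time |
|---|---|---|---|---|
| violet | 0.067 M | 45 °C | run made earlier |  |
| green | 0.15 M | 72 °C | run made earlier |  |
| delta | 0.10 M | 80 °C |  | 30 h |
| gamma | 0.10 M | 95 °C |  | 30 h |
| epsilon | 0.10 M | 65 °C |  | 30 h |
| alpha | 0.10 M | 50 °C |  | 30 h |

- violet (time / h: G / %, E / %, Z / %): 60.0: 62.0, 17.9, 19.8; 120: 49.9, 41.0, 7.5; 144: 45.9, 48.4, 5.8; 240: 31.4, 66.2, 2.3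
- green (time / h: G / %, E / %, Z / %): 3.00: 37.1, 4.4, 57.5; 6.00: 48.0, 21.1, 31.5; 15.0: 31.9, 63.2, 5.2; 40.0: 10.8, 89.6, 0

(standard deviation of a reading: 0.5 percentage points)

- at the start none of X is dissolved
- on the list of suspects stand: Z + X <-> G + Q; D <-> X; G + Q -> E

1. the best flask by share of G in all that became G or E; "all alike" if 1.5 percentage points covers them all (delta / gamma / epsilon / alpha / all alike)
2. share of G in all that became G or E, delta
3. share of G in all that became G or E, gamma
4. share of G in all that became G or E, epsilon
5. share of G in all that became G or E, alpha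

Z + X gives one G and one Q, and neither is charged, so Q equals G as long as each is used one for one. E then grows at k·G², with k the second-order rate constant. Over an interval in which G falls this way, the mean of G² is the product of G at the two ends, so, setting aside the Z that still turns in that interval, I estimate k from the last two readings of each run, with G and G′ the readings at the two ends:

k = ΔE / (Δt · G · G′)

The violet run reads 0.192 M⁻¹ h⁻¹ and the green run 2.04 M⁻¹ h⁻¹. Between 45 °C and 72 °C, k therefore climbs 1.03 powers of ten. I take log10 k as straight in temperature, which is an extrapolation for delta and gamma.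

If all Z turned at once, 1/G would rise linearly with time, and the share s = G/(G + E) would be

s = 1/(1 + N),  N = k·c·t

Here c is the Z charged and t the time. N, a Damköhler number, counts how many second-order lifetimes of G the flask has lived; for gamma it is 46.0. In logarithms, at fixed k and c, ten times the time adds one power of ten to N.

The other flasks count 0.893 in alpha, 3.32 in epsilon and 12.4 in delta. G from Z that turns late has lived less, so I expect the shares these give to lie low: 52.8% for alpha, 23.1% for epsilon, 7.46% for delta and 2.13% for gamma. I rank alpha first, with the smallest N.

The forecast also names alpha, with higher values than mine: 79% for alpha, 37% for epsilon, 13% for delta and 4.5% for gamma. Its ground is “Coolest is best for G”.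

The flasks give 77.9% in alpha, 34.6% in epsilon, 10.8% in delta and 3.57% in gamma, so alpha stands first and the forecast holds.

    Z + X ⇌ G + Q (K = 90.0, k = 1.30 M⁻¹ min⁻¹, Ea = 79.0 kJ mol⁻¹, ΔH = 17.0 kJ mol⁻¹)
    D ⇌ X, rate k2*(csat - [X]) (kL = 0.110 min⁻¹)
    G + Q → E (k = 0.0570 M⁻¹ min⁻¹, Ea = 78.0 kJ mol⁻¹)
    (constants at 80 °C)

In alpha, X stands at 7.75 mM at 30.0 h, against a saturation of 7.9 mM. Read back through s, the share of gamma means N = 27.0, less than the 46.0 I counted. Ten times the time adds one power of ten to that N, which gives 0.368%, and gamma at 300 h stands at 0.333%.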